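**Locants.** C1 is the ring-fusion carbon that carries the methyl group, C2 and C3 are the two CH2 groups of the five-membered ring, C4 is the carbinol carbon with the isopropyl group, C5 is the ring-fusion CH, C6 is the acylated carbinol CH, C7 is a CH2, C8 is the methyl-bearing alkene carbon, C9 is the alkene CH and C10 is the CH2 on C1. The same locants are used for all intermediates; compound numbers are those of the steps and of the compound list.

## Analysis of the target

Compound 27 is the 6-O-(E)-p-coumarate of the daucane diol 21: a cyclopentane (C1–C5) trans-fused along C1–C5 to a cycloheptene (C1, C5, C6, C7, C8, C9, C10) with a trisubstituted C8=C9 alkene. Four contiguous stereocentres are present: the quaternary C1, the tertiary carbinol C4, the ring-fusion methine C5 and the acylated carbinol C6. On the cyclopentane the C1 methyl group, the C4 hydroxyl group and the C5–C6 bond share one face, while C10, the isopropyl group and H5 lie on the other; the C6 oxygen lies on the face of H5, opposite to the C1 methyl group. The tertiary alcohol can dehydrate under acid, the alkene can migrate, and the p-hydroxycinnamate is base-labile, a Michael acceptor and light-sensitive at its E double bond, so it has to be attached after any photochemistry. The hard part is C5, a methine between two fully substituted carbons, together with the trans-fused seven-membered ring and its hindered, stereodefined oxygen at C6. The strategy rests on a hidden p-menthane: if C6 is placed between C4 and C5, the carbons C1, C2, C3, C4, C6 and C5 form a cyclohexane with the methyl group on C1 para to the isopropyl group on C4. C4 already carries its oxygen in that ring, exactly as in the terpene alcohol 1, whose (S) configuration is the one needed.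

## Retrosynthetic reasoning

**Ester bond at C6.** Target 27 is first unmasked to the aryl silyl ether 26, and 26 is cut at the acyl–oxygen bond into the diol 21 and the protected acid 24, which comes from 22. This keeps the sensitive cinnamate out of all earlier chemistry and makes the route convergent. The forward reaction has to acylate a hindered secondary alcohol next to a tertiary one, which is a matter of rate only, and the phenol must be masked so that the activated acid cannot acylate itself.

**C8=C9.** The ring alkene is cut next: 21 comes from its silyl ether 20, and 20 from the diene 19 by ring-closing metathesis. No other bond of the seven-membered ring can be made from two unfunctionalised chains, and the cut exposes an allyl group on C1 and a methallyl group on C6. The forward reaction must join a monosubstituted and a 1,1-disubstituted alkene that sit trans on the cyclopentane; the position of the alkene is then fixed by construction.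

**C6–C7.** Diene 19 is cut between C6 and C7 into the aldehyde 16 and the methallyl nucleophile 18 made from 17. A cut at C5–C6 instead would require bond formation at the most crowded carbon. Aldehyde 16 comes from ester 14 through alcohol 15. The forward addition creates the C6 stereocentre and must choose the correct face of the formyl group.

**C4–C5 (key disconnection).** In 14 the C4–C5 bond is cut and C4 is reconnected to C6, which leads back through the ketene 12 to the six-membered diazo ketone 11; the C5 epimer 13 converges on 14. This is the one bond whose removal uncovers the p-menthane ring; cutting C1–C5 or C3–C4 leads to no recognisable building block. The gain is that C4 arrives complete from the terpene, C1 can be made by cyclohexenone chemistry, and C5 becomes a centre under thermodynamic control. The forward reaction is a Wolff rearrangement in which C4 migrates with retention.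

**Diazo group on C5.** Diazo ketone 11 comes from ketone 9 through the activated diketone 10. C5 is the only position of 9 that can enolise, because the other α-carbon, C4, is fully substituted.

**C1–C10.** Ketone 9 is cut at the allyl bond into the enone 7 and the allylsilane 8. The allyl bond is chosen and not the methyl bond, because the methyl group is native to the terpene and conjugate addition to the β-methyl enone is the polarity-matched way to the quaternary carbon. The forward reaction must bring the allyl group in trans to the C4 oxygen.

**Carbonyl at C6.** Enone 7 is traced back to 6, then through 5 and 4 to the epoxide 3, to the silyl ether 2 and to 1. The C6 oxygen is not introduced by direct allylic C–H oxidation of 2: the two ring methylene groups C6 and C2 compete, and C6 is the neopentyl one beside the carbinol. Instead, oxygen is first placed on C1: epoxide 3 is opened at C5, and the selenoxide 5 can only take a hydrogen from C6, which gives 6 with a C5=C6 alkene. Oxidative 1,3-transposition then moves the oxygen to C6 and the alkene back to C1=C5 without regiochemical ambiguity.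

## Alternatives that were turned down

**Alternative 1:** cyclopropylcarbinyl to homoallyl ring expansion.
- Disconnection: in the diol A1 (identical with 21) the C6–O bond and the C8=C9 π bond are traced back to a cyclopropylcarbinyl cation. C6 is reconnected to C8, so that C7 becomes the methylene of a cyclopropane fused to a six-membered ring (C1, C5, C6, C8, C9, C10) with the leaving oxygen on C9; this is the tricyclic diol A2.
- Forward key step: solvolysis of A2 in dilute aqueous acid. Ionisation at C9 breaks C6–C8, forms C8=C9, and the aqueous medium hydrates C6, expanding the six-membered ring to the seven-membered one.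
- For: the reaction type is well known (it is the behaviour of the i-steroids). The alkene position is unambiguous, and the C6 oxygen enters anti to the breaking C6–C8 bond, so C6 is set stereospecifically. On this point it is stronger than the chosen route, which relies on an addition to an aldehyde whose facial preference is only predicted. It also delivers the free diol directly.
- Against: A2 is a trans-fused hydrindane with a cyclopropane and six stereocentres, two of which (C6, C8) exist only to be destroyed. Nothing in the terpene pool maps onto it, so the difficulty is moved into the synthesis of A2. The tertiary C4 alcohol must also survive the acid, and return of the nucleophile to C9 competes.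
- Comparison: the chosen strategy offers in place of the stereospecific C6 a short, cheap entry in which C4, its isopropyl group and the methyl group on C1 are present from the first step.

**Alternative 2:** carbenoid cyclopropanation and Cope rearrangement, a (4+3) annulation.
- Disconnection: C1–C10 and C7–C8 are cut, giving the ketal diene A4 (C1=C5–C6=C7) and the vinyl diazo ester A5 (C8–C9=C10).
- Forward key step: a chiral dirhodium tetracarboxylate, Rh2(O2CR)4 with chiral carboxylates, converts A5 into a vinylcarbenoid that cyclopropanates the vinyl group of A4. The cis-divinylcyclopropane then undergoes Cope rearrangement to the hydroazulene A3.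
- For: this is the most convergent plan. Two C–C bonds, the seven-membered ring and the quaternary C1 are made in one catalytic, enantioselective operation from achiral pieces. It reaches the bicyclic core in fewer steps than the chosen route and does not depend on the optical purity of a terpene; on these points it is stronger.
- Against: A3 is wrong at three places. C8 carries an ester where a methyl group is needed, and deoxygenation through an allylic derivative risks alkene transposition. C4 is a masked ketone, so the isopropyl group and the carbinol stereocentre must still be made by adding a branched nucleophile to a hindered, enolisable ketone. C5=C6 must be hydrated with defined faces. The Cope step must also form a quaternary carbon from a tetrasubstituted alkene terminus, where rate and enantiocontrol are least secure.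
- Comparison: the chosen strategy is linear but introduces every carbon at its final oxidation level and has C4 finished from the start.

**Alternative 3:** silicon-tethered radical cyclisation with allyl trapping.
- Disconnection: C5–C6 and C1–C10 are cut across the C1=C5 alkene of the cyclopentenyl bromomethylsilyl ether A7.
- Forward key step: a tin-mediated radical chain turns the C–Br bond of A7 into a radical that cyclises 5-exo onto C5. The tertiary radical at C1 is trapped by the allylstannane A8 on the face away from the new ring, giving the oxasilolane A6.
- For: the tether forces C6 cis to the C4 oxygen, so C5 is fixed by construction. The chosen route needs an equilibration there, so on this point the alternative is stronger. Both bonds are made directly on the five-membered ring, and no ring contraction is needed.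
- Against: intermolecular trapping of a hindered tertiary radical to form a quaternary carbon is slow compared with chain-terminating reduction. Tin is used stoichiometrically. A7 needs an enantiopure tertiary cyclopentenol with an isopropyl group, for which neither a chiral-pool source nor a dependable catalytic addition exists. After C–Si oxidation the route reaches the same stage as 15 and 16, so the C6 problem of the chosen route remains.
- Comparison: the chosen strategy gives up the tether control of C5 but obtains the C4 stereocentre from 1 and uses only carbonyl and photochemical steps of known type.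

Key step: step 7

Remark: commercial (S)-(+)-terpinen-4-ol (1) is assumed to be of high enantiomeric purity; less pure material would be upgraded before step 1. In 3, 4, 5 and 6 the configuration at the former alkene carbons C1 and C5 is left open, because all isomers converge on 7.

## Route

Step 1
Reactants: 1 (S)-terpinen-4-ol
Product: 2 (S)-terpinen-4-yl tert-butyldimethylsilyl ether
Conditions: TBSOTf, 2,6-lutidine, CH2Cl2, 0 °C to rt
Reagents that add atoms: tert-butyldimethylsilyl trifluoromethanesulfonate, CC(C)(C)[Si](C)(C)OS(=O)(=O)C(F)(F)F
Why: Silylation of a tertiary alcohol with a silyl triflate and a hindered base; the ether keeps the C4 oxygen from attacking C1 across the ring once C1 is made electrophilic and from competing in the later transposition, and C4 itself is not touched.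

Step 2
Reactants: 2 (S)-terpinen-4-yl tert-butyldimethylsilyl ether
Product: 3 epoxide of 2 at C1–C5 (both faces)
Conditions: mCPBA, NaHCO3, CH2Cl2, 0 °C
Reagents that add atoms: 3-chloroperoxybenzoic acid, O=C(OO)c1cccc(Cl)c1
Why: Prilezhaev epoxidation of the only alkene, which is trisubstituted and electron-rich; the buffer protects the epoxide from acid, and the face of attack is irrelevant because C1 and C5 become sp2 again in step 4.

Step 3
Reactants: 3 epoxide of 2 at C1–C5
Product: 6 tertiary allylic alcohol with hydroxyl on C1 and a C5=C6 alkene, via hydroxy selenide 4 (not isolated), via selenoxide 5 (not isolated)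
Conditions: (PhSe)2, NaBH4, EtOH, reflux; then 30% H2O2, pyridine, THF, 0 °C to rt
Reagents that add atoms: none
Why: Benzeneselenolate opens the epoxide by SN2 attack at the less substituted carbon C5; oxidation gives the selenoxide, whose syn elimination can only take a hydrogen from C6 because C1 has none. This known epoxide to allylic alcohol sequence therefore fixes the alkene at C5=C6 and leaves the oxygen on C1.

Step 4
Reactants: 6 tertiary allylic alcohol
Product: 7 (6R)-6-(tert-butyldimethylsilyloxy)-3-methyl-6-(propan-2-yl)cyclohex-2-en-1-one
Conditions: pyridinium chlorochromate [C5H5NH][CrO3Cl], 4 Å molecular sieves, CH2Cl2, rt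
Reagents that add atoms: pyridinium chlorochromate, [O-][Cr](=O)(=O)Cl.c1cc[nH+]cc1
Why: Babler–Dauben oxidative transposition: the tertiary chromate ester shifts [3,3] to C6, where it is oxidised to the ketone, and the alkene returns to C1=C5. The same reaction is known for making 3-substituted 6,6-disubstituted cyclohexenones, where the chromate also has to move next to a quaternary carbon.

Step 5
Reactants: 7 silyloxy enone; 8 allyltrimethylsilane
Product: 9 (3R,6R)-6-(tert-butyldimethylsilyloxy)-3-methyl-6-(propan-2-yl)-3-(prop-2-en-1-yl)cyclohexan-1-one
Conditions: TiCl4, CH2Cl2, −78 °C; then aq. NaHCO3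
Reagents that add atoms: none
Why: Hosomi–Sakurai conjugate allylation forms the C1–C10 bond and the quaternary centre. In the half-chair of 7 the isopropyl group on C4 is pseudo-equatorial and the silyloxy group pseudo-axial; axial attack through a chair-like transition state then brings the allyl group in on the face opposite to the silyloxy group, so that C10 is trans to the C4 oxygen as in 27. The tertiary silyl ether is expected to survive TiCl4 at −78 °C.

Step 6
Reactants: 9 allyl ketone
Product: 11 (3R,6R)-6-(tert-butyldimethylsilyloxy)-2-diazo-3-methyl-6-(propan-2-yl)-3-(prop-2-en-1-yl)cyclohexan-1-one, via trifluoroacetyl ketone 10 (not isolated)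
Conditions: LiN(SiMe3)2, THF, −78 °C; CF3CO2CH2CF3, −78 °C; aq. HCl work-up; then MsN3, Et3N, H2O, MeCN, rt
Reagents that add atoms: methanesulfonyl azide, CS(=O)(=O)N=[N+]=[N-]
Why: Regitz-type diazo transfer with trifluoroacetyl activation: the enolate is acylated at C5, and the 1,3-dicarbonyl compound takes up the diazo group while the trifluoroacetyl group leaves as the sulfonyl amide. C5 is the only position that can enolise because the other α-carbon, C4, is fully substituted; the method is chosen because simple formylation often fails next to a quaternary carbon.

Step 7
Reactants: 11 diazo ketone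
Product: 14 methyl cyclopentanecarboxylate with the ester group on C5 cis to the C1 methyl and C4 silyloxy groups, via ketene 12 (not isolated), via C5-epimeric ester 13 (not isolated)
Conditions: hν (medium-pressure Hg lamp, Pyrex filter), degassed MeOH, 0 °C to rt; then NaOMe, MeOH, 50 °C
Reagents that add atoms: methanol, CO
Why: Excitation of the diazo ketone, which the ring holds in the s-cis geometry, expels N2 while C4 shifts from C6 to C5 (Wolff rearrangement), so that the C4–C5 bond forms, C6 leaves the ring as the ketene carbon of 12, and methanol adds to 12 with protonation at C5 to give the esters 13 and 14. The closest known reaction type is the photochemical ring contraction of 2-diazocyclohexanones to cyclopentanecarboxylic esters. The five-membered ring C1–C5 is closed by this 1,2-shift inside the six-membered ring, a ring contraction, not by an end-to-end cyclisation. C4 migrates with retention and C1 is not involved, so both keep the configuration set earlier. The new stereocentre C5 is placed under thermodynamic control: NaOMe equilibrates the epimers through the ester enolate towards 14, in which the ester group is trans to the isopropyl group and lies next to the smaller silyloxy oxygen and methyl group. Regioselectivity is not in question, since C4 is the only carbon on the carbonyl group that can migrate. Competing carbene pathways are limited by the substrate: C1 has no hydrogen for a 1,2-hydride shift, and addition to the allyl double bond would require a bicyclo[2.1.0]pentane. Pyrex-filtered light leaves the isolated alkene and the silyl ether untouched, and the light-sensitive cinnamate is not yet present.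

Step 8
Reactants: 14 methyl ester
Product: 15 primary alcohol (hydroxymethyl group on C5)
Conditions: LiAlH4, THF, 0 to 40 °C
Reagents that add atoms: none
Why: Hydride reduction of a hindered ester to the primary alcohol; a small, strong hydride donor is used because C6 is flanked by two quaternary carbons, and the silyl ether and the terminal alkene are inert.

Step 9
Reactants: 15 primary alcohol
Product: 16 aldehyde (formyl group on C5)
Conditions: Dess–Martin periodinane, pyridine, CH2Cl2, 0 °C to rt
Reagents that add atoms: none
Why: Dess–Martin oxidation under buffered conditions stops at the aldehyde; C5 already has its more stable configuration, so it is not at risk.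

Step 10
Reactants: 16 aldehyde; 17 3-bromo-2-methylprop-1-ene
Product: 19 homoallylic alcohol with (S) configuration at C6, via methallylmagnesium bromide 18 (not isolated)
Conditions: Mg, Et2O, 0 °C (17 to 18); then 16, THF, −78 °C; aq. NH4Cl
Reagents that add atoms: none
Why: Addition of an allylic Grignard reagent to an aldehyde forms C6–C7 and the C6 stereocentre. In the reactive rotamer the formyl hydrogen, not the oxygen, should point into the pocket between the quaternary carbons C1 and C4, and the reagent should approach past the C1 methyl group, away from the much larger silyloxy group. This places the C6 oxygen on the face of H5 as in 27; it is a prediction from models and is treated as a risk below.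

Step 11
Reactants: 19 diene
Product: 20 (3R,3aS,4S,8aR)-3-(tert-butyldimethylsilyloxy)-6,8a-dimethyl-3-(propan-2-yl)-1,2,3,3a,4,5,8,8a-octahydroazulen-4-ol
Conditions: second-generation Grubbs catalyst (H2IMes)(PCy3)Cl2Ru=CHPh (5 mol %), CH2Cl2 (5 mM), 40 °C
Reagents that add atoms: none
Why: Ring-closing metathesis: the catalyst loads on the monosubstituted allyl alkene and closes onto the 1,1-disubstituted methallyl alkene, which gives the trisubstituted C8=C9 bond and the seven-membered ring with loss of ethene. The two chains are trans on C1 and C5, so the ring fusion is trans, and the free hydroxyl group is tolerated.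

Step 12
Reactants: 20 silyl ether
Product: 21 (3R,3aS,4S,8aR)-6,8a-dimethyl-3-(propan-2-yl)-1,2,3,3a,4,5,8,8a-octahydroazulene-3,4-diol
Conditions: Bu4NF, THF, 60 °C
Reagents that add atoms: none
Why: Fluoride cleavage of the tertiary silyl ether, which needs heat; nothing else in 20 is sensitive to fluoride, and no stereocentre is involved.

Step 13
Reactants: 22 (E)-p-coumaric acid
Product: 24 (E)-3-[4-(tert-butyldimethylsilyloxy)phenyl]prop-2-enoic acid, via bis-silyl derivative 23 (not isolated)
Conditions: TBSCl, imidazole, DMF, rt; then AcOH/THF/H2O, rt
Reagents that add atoms: tert-butyldimethylsilyl chloride, CC(C)(C)[Si](C)(C)Cl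
Why: Both acidic hydroxyl groups are silylated, and the silyl ester, which is far more labile than the aryl silyl ether, is then hydrolysed selectively by aqueous acetic acid.

Step 14
Reactants: 21 diol; 24 protected acid
Product: 26 (3R,3aS,4S,8aR)-3-hydroxy-6,8a-dimethyl-3-(propan-2-yl)-1,2,3,3a,4,5,8,8a-octahydroazulen-4-yl (E)-3-[4-(tert-butyldimethylsilyloxy)phenyl]prop-2-enoate, via mixed anhydride 25 (not isolated)
Conditions: 2,4,6-Cl3C6H2COCl, Et3N, THF, rt (24 to 25); then 21, DMAP, toluene, rt to 60 °C
Reagents that add atoms: none
Why: Yamaguchi esterification: DMAP transfers the cinnamoyl group from the mixed anhydride to the hindered secondary C6 hydroxyl group, while the tertiary C4 hydroxyl group does not react. No stereocentre is touched and the E alkene is retained.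

Step 15
Reactants: 26 silyl-protected ester
Product: 27 (3R,3aS,4S,8aR)-3-hydroxy-6,8a-dimethyl-3-(propan-2-yl)-1,2,3,3a,4,5,8,8a-octahydroazulen-4-yl (E)-3-(4-hydroxyphenyl)prop-2-enoate
Conditions: Bu4NF, AcOH, THF, 0 °C
Reagents that add atoms: none
Why: Buffered fluoride cleaves the aryl silyl ether within minutes at 0 °C, because phenoxide is a good leaving group on silicon; the cinnamate ester, the tertiary alcohol and the alkenes are left alone.

## Compound list

1 | (S)-terpinen-4-ol, (1S)-4-methyl-1-(propan-2-yl)cyclohex-3-en-1-ol | CC1=CC[C@](O)(C(C)C)CC1 | starting material
2 | (1S)-1-(tert-butyldimethylsilyloxy)-4-methyl-1-(propan-2-yl)cyclohex-3-ene | CC1=CC[C@](O[Si](C)(C)C(C)(C)C)(C(C)C)CC1 | intermediate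
3 | 4-(tert-butyldimethylsilyloxy)-1-methyl-4-(propan-2-yl)-7-oxabicyclo[4.1.0]heptane, silyloxy carbon as in 1, both epoxide faces | CC12OC1C[C@](O[Si](C)(C)C(C)(C)C)(C(C)C)CC2 | intermediate
4 | 4-(tert-butyldimethylsilyloxy)-1-methyl-2-(phenylselanyl)-4-(propan-2-yl)cyclohexan-1-ol, silyloxy carbon as in 1 | CC1(O)CC[C@@](O[Si](C)(C)C(C)(C)C)(C(C)C)CC1[Se]c1ccccc1 | intermediate
5 | selenoxide of 4 | CC1(O)CC[C@@](O[Si](C)(C)C(C)(C)C)(C(C)C)CC1[Se](=O)c1ccccc1 | intermediate
6 | 4-(tert-butyldimethylsilyloxy)-1-methyl-4-(propan-2-yl)cyclohex-2-en-1-ol, silyloxy carbon as in 1, both C1 epimers | CC1(O)CC[C@@](O[Si](C)(C)C(C)(C)C)(C(C)C)C=C1 | intermediate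
7 | (6R)-6-(tert-butyldimethylsilyloxy)-3-methyl-6-(propan-2-yl)cyclohex-2-en-1-one | CC1=CC(=O)[C@](O[Si](C)(C)C(C)(C)C)(C(C)C)CC1 | intermediate
8 | allyltrimethylsilane | C=CC[Si](C)(C)C | starting material
9 | (3R,6R)-6-(tert-butyldimethylsilyloxy)-3-methyl-6-(propan-2-yl)-3-(prop-2-en-1-yl)cyclohexan-1-one, allyl trans to silyloxy | C=CC[C@@]1(C)CC[C@@](O[Si](C)(C)C(C)(C)C)(C(C)C)C(=O)C1 | intermediate
10 | 2-(trifluoroacetyl) derivative of 9 (keto and enol forms) | C=CC[C@@]1(C)CC[C@@](O[Si](C)(C)C(C)(C)C)(C(C)C)C(=O)C1C(=O)C(F)(F)F | intermediate
11 | (3R,6R)-6-(tert-butyldimethylsilyloxy)-2-diazo-3-methyl-6-(propan-2-yl)-3-(prop-2-en-1-yl)cyclohexan-1-one | C=CC[C@@]1(C)CC[C@@](O[Si](C)(C)C(C)(C)C)(C(C)C)C(=O)C1=[N+]=[N-] | intermediate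
12 | ketene: [2-(tert-butyldimethylsilyloxy)-5-methyl-2-(propan-2-yl)-5-(prop-2-en-1-yl)cyclopentylidene]methanone, C1 and C4 as in 11 | C=CC[C@@]1(C)CC[C@@](O[Si](C)(C)C(C)(C)C)(C(C)C)C1=C=O | intermediate
13 | C5 epimer of 14 (ester group cis to isopropyl and allyl) | C=CC[C@@]1(C)CC[C@@](O[Si](C)(C)C(C)(C)C)(C(C)C)[C@H]1C(=O)OC | intermediate
14 | methyl 2-(tert-butyldimethylsilyloxy)-5-methyl-2-(propan-2-yl)-5-(prop-2-en-1-yl)cyclopentane-1-carboxylate, ester group cis to the silyloxy and methyl groups, allyl trans to silyloxy | C=CC[C@@]1(C)CC[C@@](O[Si](C)(C)C(C)(C)C)(C(C)C)[C@@H]1C(=O)OC | intermediate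
15 | primary alcohol from 14 (CH2OH in place of CO2CH3, same configuration) | C=CC[C@@]1(C)CC[C@@](O[Si](C)(C)C(C)(C)C)(C(C)C)[C@@H]1CO | intermediate
16 | aldehyde from 15 (CHO on C5, same configuration) | C=CC[C@@]1(C)CC[C@@](O[Si](C)(C)C(C)(C)C)(C(C)C)[C@@H]1C=O | intermediate
17 | 3-bromo-2-methylprop-1-ene | C=C(C)CBr | starting material
18 | (2-methylprop-2-en-1-yl)magnesium bromide, CH2=C(CH3)CH2MgBr | C=C(C)C[Mg]Br | intermediate
19 | (1S)-1-[cyclopentyl of 16]-3-methylbut-3-en-1-ol: methallyl adduct of 16, C6 carbinol (S), oxygen on the face of H5 | C=CC[C@@]1(C)CC[C@@](O[Si](C)(C)C(C)(C)C)(C(C)C)[C@@H]1[C@@H](O)CC(C)=C | intermediate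
20 | (3R,3aS,4S,8aR)-3-(tert-butyldimethylsilyloxy)-6,8a-dimethyl-3-(propan-2-yl)-1,2,3,3a,4,5,8,8a-octahydroazulen-4-ol | CC1=CC[C@@]2(C)CC[C@@](O[Si](C)(C)C(C)(C)C)(C(C)C)[C@@H]2[C@@H](O)C1 | intermediate
21 | jaeschkeanadiol, (3R,3aS,4S,8aR)-6,8a-dimethyl-3-(propan-2-yl)-1,2,3,3a,4,5,8,8a-octahydroazulene-3,4-diol | CC1=CC[C@@]2(C)CC[C@@](O)(C(C)C)[C@@H]2[C@@H](O)C1 | intermediate
22 | (E)-p-coumaric acid | O=C(O)/C=C/c1ccc(O)cc1 | starting material
23 | tert-butyldimethylsilyl (E)-3-[4-(tert-butyldimethylsilyloxy)phenyl]prop-2-enoate | CC(C)(C)[Si](C)(C)OC(=O)/C=C/c1ccc(O[Si](C)(C)C(C)(C)C)cc1 | intermediate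
24 | (E)-3-[4-(tert-butyldimethylsilyloxy)phenyl]prop-2-enoic acid | O=C(O)/C=C/c1ccc(O[Si](C)(C)C(C)(C)C)cc1 | intermediate
25 | mixed anhydride of 24 with 2,4,6-trichlorobenzoic acid | O=C(OC(=O)c1c(Cl)cc(Cl)cc1Cl)/C=C/c1ccc(O[Si](C)(C)C(C)(C)C)cc1 | intermediate
26 | (3R,3aS,4S,8aR)-3-hydroxy-6,8a-dimethyl-3-(propan-2-yl)-1,2,3,3a,4,5,8,8a-octahydroazulen-4-yl (E)-3-[4-(tert-butyldimethylsilyloxy)phenyl]prop-2-enoate | CC1=CC[C@@]2(C)CC[C@@](O)(C(C)C)[C@@H]2[C@@H](OC(=O)/C=C/c2ccc(O[Si](C)(C)C(C)(C)C)cc2)C1 | intermediate
27 | (3R,3aS,4S,8aR)-3-hydroxy-6,8a-dimethyl-3-(propan-2-yl)-1,2,3,3a,4,5,8,8a-octahydroazulen-4-yl (E)-3-(4-hydroxyphenyl)prop-2-enoate | CC1=CC[C@@]2(C)CC[C@@](O)(C(C)C)[C@@H]2[C@@H](OC(=O)/C=C/c2ccc(O)cc2)C1 | target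

## Step count and risks

Total: 15 steps. Longest linear sequence: 14 steps (steps 1 to 12, 14 and 15, from 1 to 27); step 13 is a one-step side branch. Stereocentres: C4 comes from 1, C1 is set in step 5, C5 in step 7 and C6 in step 10.

**Step 7 (key step).** The excited diazo ketone may be diverted from the 1,2-shift into insertion into the O–H bond of the solvent or into migration of a C1 substituent to the carbene carbon, because the migrating carbon is fully substituted and crowded. In the second stage, enolisation at C5 between two quaternary carbons may be slow, or the ester enolate may lose silanolate. Should the ester not equilibrate cleanly, the same adjustment can be made one step later on 16 with a mild amine base. Fallback with a different ring contraction: starting from 9, the lithium enolate (LiN(SiMe3)2, THF, −78 °C) is brominated with N-bromosuccinimide to the C5-bromo ketone F1. NaOMe in MeOH then adds to the C6 carbonyl group, and the C6–C4 bond migrates to C5 with loss of bromide (quasi-Favorskii rearrangement; no cyclopropanone can form because C4 has no hydrogen). The methoxide also equilibrates C5, and the route is rejoined at 14.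

**Step 5.** Facial selectivity may be poor, because the controlling centre C4 is 1,4 to the reacting carbon C1, and chelation of TiCl4 between the carbonyl and silyloxy oxygens would favour the other half-chair; partial loss of the silyl ether is a second concern. Fallback that replaces 1,4- by 1,2-induction: starting from 7, allylmagnesium bromide (CH2=CHCH2MgBr, THF, −78 °C) adds to the C6 carbonyl group anti to the neighbouring pseudo-axial silyloxy group and gives the tertiary dienol F2. KH and 18-crown-6 in THF then induce the anionic oxy-Cope rearrangement, which carries the allyl group suprafacially from C6 to C1; protonation of the enolate rejoins the route at 9.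

**Step 10.** The addition may show poor or reversed facial selectivity, because both faces of the formyl group are flanked by quaternary carbons and the prediction rests on a rotamer argument. Fallback that replaces steric control by chelation control: starting from 15, Bu4NF in THF removes the silyl group to give the diol F3. The primary alcohol is oxidised selectively (TEMPO, PhI(OAc)2, CH2Cl2) to the hydroxy aldehyde F4, which is used at once because it can undergo retro-aldol cleavage. An excess of 18 at −78 °C first forms the magnesium alkoxide at C4, which chelates the formyl oxygen, and then adds to the exposed face of the chelate, away from C1, giving the diene diol F5 with the same C6 configuration as 19. Ring-closing metathesis with the second-generation Grubbs catalyst rejoins the route at 21, so that steps 11 and 12 are no longer needed.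

**Step 4.** The 1,3-shift may be slow or incomplete, because the chromate ester has to move to the neopentyl carbon C6 next to the silyloxy-bearing centre, and dehydration of the tertiary allylic alcohol to dienes would then compete. Fallback by direct C–H oxidation: starting from 2, CrO3 with 3,5-dimethylpyrazole (hexavalent chromium, CH2Cl2, −20 °C) oxidises the allylic methylene groups and gives 7 together with the C2-oxo regioisomer F6, from which 7 is separated by chromatography; the route is rejoined at 7, and steps 2 to 4 are bypassed.

## Further compounds

F1 | step 7 | C5-bromo ketone: 2-bromo derivative of 9 | C=CC[C@@]1(C)CC[C@@](O[Si](C)(C)C(C)(C)C)(C(C)C)C(=O)C1Br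
F2 | step 5 | 6-(tert-butyldimethylsilyloxy)-3-methyl-6-(propan-2-yl)-1-(prop-2-en-1-yl)cyclohex-2-en-1-ol, allyl trans to silyloxy | C=CC[C@@]1(O)C=C(C)CC[C@@]1(O[Si](C)(C)C(C)(C)C)C(C)C
F3 | step 10 | diol: desilylated 15 | C=CC[C@@]1(C)CC[C@@](O)(C(C)C)[C@@H]1CO
F4 | step 10 | hydroxy aldehyde: desilylated 16 | C=CC[C@@]1(C)CC[C@@](O)(C(C)C)[C@@H]1C=O
F5 | step 10 | diene diol: desilylated 19 | C=CC[C@@]1(C)CC[C@@](O)(C(C)C)[C@@H]1[C@@H](O)CC(C)=C
F6 | step 4 | 5-(tert-butyldimethylsilyloxy)-2-methyl-5-(propan-2-yl)cyclohex-2-en-1-one, silyloxy carbon as in 1 | CC1=CC[C@](O[Si](C)(C)C(C)(C)C)(C(C)C)CC1=O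
A1 | alternative 1 | jaeschkeanadiol (identical with 21) | CC1=CC[C@@]2(C)CC[C@@](O)(C(C)C)[C@@H]2[C@@H](O)C1
A2 | alternative 1 | tricyclic cyclopropylcarbinol: trans-hydrindane with C7 bridging C6 and C8, hydroxyl groups on C4 and C9 (either C9 epimer) | C[C@]12CC[C@@](O)(C(C)C)[C@@H]1[C@H]3C[C@@]3(C)C(O)C2
A3 | alternative 2 | ketal-protected hydroazulene diene with methyl ester on C8 | COC(=O)C1=CC[C@@]2(C)CCC3(OCCO3)C2=CC1
A4 | alternative 2 | 7-methyl-6-vinyl-1,4-dioxaspiro[4.4]non-6-ene | C=CC1=C(C)CCC12OCCO2
A5 | alternative 2 | methyl 2-diazobut-3-enoate | C=CC(=[N+]=[N-])C(=O)OC
A6 | alternative 3 | cis-fused oxasilolane with C6 on C5 and allyl on C1 | C=CC[C@@]1(C)CC[C@@](O3)(C(C)C)[C@@H]1C[Si]3(C)C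
A7 | alternative 3 | (bromomethyl)dimethylsilyl ether of 2-methyl-1-(propan-2-yl)cyclopent-2-en-1-ol | CC1=C[C@](O[Si](C)(C)CBr)(C(C)C)CC1
A8 | alternative 3 | allyltributylstannane | C=CC[Sn](CCCC)(CCCC)CCCC
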